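## Structural features

The target is a flavonol without stereocentres. Ring A (benzo) is fused to the 4-pyranone ring C at C4a–C8a, and ring B is a phenyl group bound to C2 through the single bond C2–C1'. Seven oxygens sit on the periphery: ring A has a hydroxyl at C5 and methoxyls at C7 and C8 (C6 is CH); ring C has the enolic 3-hydroxyl; ring B has hydroxyls at C2' and C4' and a methoxyl at C5' (C3' and C6' are CH). O3 and O5 flank the C4 carbonyl and can chelate, which sets them apart from every other oxygen. The compound is an electron-rich polyphenol: the 3-hydroxy enone is oxidised in aerated base, the pyranone opens with strong nucleophiles, and hot mineral acid could scramble ring A by opening and reclosing through O5 instead of O1. The late steps must therefore be mild. The real difficulty is not the carbon skeleton but telling the oxygens apart: three methyl ethers must stand beside four free hydroxyls, and O4'/O5' is a hydroxyl–methoxyl pair on neighbouring carbons. The key step uses the pattern of ring B: C2'–C3'–C4'–C5' has the oxygenation of a 4-methoxyacetoacetate chain, and C1'–C6' is a two-carbon unit that can be an alkyne already bound to C2, so ring B can be grown on the chromone with its oxygens in their final state.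

## Logic of the disconnections

**15 ⇒ 14.** The O3–CH3 and O5–CH3 bonds are restored. These two oxygens are the only ones next to the C4 carbonyl, so they are the only methyl ethers that a chelating Lewis acid can single out. Keeping them methylated makes every earlier intermediate aprotic at rings A and C and prevents O3 from cyclising onto the alkyne of 9. The gain is a protecting group that arrives with the starting materials at no cost in steps. The demand is a reagent that cleaves through both the six-membered chelate (O5) and the five-membered chelate (O3) and spares O7, O8 and O5' beside the free O2' and O4'. A reagent that reaches only the peri oxygen O5 would not suffice.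

**14 ⇒ 9 + 12.** C1'–C2' and C5'–C6' are cut, which removes ring B. The four carbons C2'–C5' with all three ring-B oxygens go to 12, and C1'/C6' remain as the alkyne of 9. Ring B then needs no protecting groups, and both partners are small and aprotic. The demand is a cycloaddition onto an alkyne that is activated only through the pyranone enone, with one regiochemistry and an aromatisation that keeps the C5' methoxyl.

**12 ⇒ 11 ⇒ 10.** The two O–Si bonds are cut in turn, leading to a commercial β-keto ester that already holds the future C5' methoxyl. The demand is γ-deprotonation of 11 at the methoxy-bearing carbon and strict exclusion of moisture.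

**9 ⇒ 8.** The terminal C–H is exchanged for C–Si. The silyl cap protects the alkyne terminus from bases and nucleophiles during ring C construction. The forward step must remove silicon without nucleophilic addition to the activated alkyne.

**8 ⇒ 4 + 6 (through 7).** C2–C3 and O1–C2 are cut, which removes ring C. C2 and the alkyne come from the acyl chloride 6; C3 with its methoxyl, C4 and ring A come from 4. The demand is C-acylation of an α-methoxy ketone by an alkynoyl chloride without conjugate addition, then ring closure by the phenol oxygen on the alkynyl ketone and not by the enol oxygen on the alkyne.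

**6 ⇒ 5.** The C–Cl bond is cut, leading to the commercial acid.

**4 ⇒ 1 + 2 (through 3).** The aryl–acyl bond C4–C4a is cut, and the methyl group is restored on the oxygen that becomes O1. Arene 1 has two equivalent free positions, so the acylation is unambiguous. The forward step must also free the phenol at the future O1, because ring C cannot be closed on a methyl ether. This means cleaving the ortho methoxyl that lies between the acyl group and a second methoxyl, not the other ortho methoxyl.

## Other disconnections considered

**Alternative 1:** The cut runs through ring A at C4–C4a and C5–O5. Fluoride would release the aryne from silyl triflate A2, and benzyloxyacetic acid A3 would add across it to give ketone A1. The carboxylate oxygen attacks the aryne carbon remote from the methoxymethoxy group, the aryl anion attacks the ester carbonyl, and the four-membered intermediate opens to the ortho-acyl phenoxide.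
- In its favour: acyl group and phenol oxygen arrive in one operation. The position of the free hydroxyl is fixed by aryne polarisation, not by a selective demethylation. A benzyl group on the future O3 would allow a hydrogenolytic endgame without Lewis acid. On these two points the alternative is equal to or better than the chosen plan, which relies on a directed demethylation in step 1 and a Lewis acid in step 8.
- Against it here: the free hydroxyl of A1 is O5, not O1, so it must be capped and the methoxymethyl ether removed before ring C can be closed. A2 is a pentasubstituted benzene that needs several steps. Protonation of the aryl anion to a simple aryl ester can compete with insertion.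
- Comparison: in structure A1 is the counterpart of 4, which the chosen plan reaches in one step from a commercial arene, and A1 contains neither ring C nor ring B. In mechanism both plans depend on polarity-controlled regiochemistry. In step economy the alternative is clearly longer.

**Alternative 2:** The cut removes ring A at C5–C6, C7–C8 and C8–C8a. Carbene complex A5, a Cr(CO)5 methoxycarbene complex of zerovalent chromium that already carries rings B and C, would combine with methoxyacetylene A6 and one CO ligand in a Dötz benzannulation to give the 8-hydroxychromone A4.
- In its favour: three C–C bonds and ring A form in one step. The ring A oxygens emerge fully differentiated (O8 free, O5 and O7 methylated). On this differentiation it is equal to or better than the chosen plan, and it shares with it the idea of making an arene de novo.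
- Against it here: chromium is stoichiometric. A5 would have to be made by metalating a highly substituted 4-pyranone next to its carbonyl. A6 is volatile and sensitive. The pyranone alkene is electron-poor and carries the ring oxygen at its β-carbon, so annulation without CO insertion may compete. After the key step O8 must be methylated, O5 demethylated and three benzyl groups removed.
- Comparison: in structure it solves ring A and leaves ring B to a separate multistep synthesis, whereas the chosen plan makes ring B with its final oxygen pattern. In mechanism both rest on one regiochemical preference. In step economy and safety the chosen plan, which uses no transition metal, is ahead.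

**Alternative 3:** The cut is O1–C2 of ring C. Aurone A9 would take up bromine to give dibromide A8, and ethanolic alkali would open the five-membered ring at its O–C2 bond. The phenoxide then displaces the benzylic bromide and tautomerisation gives flavonol A7 (Auwers synthesis).
- In its favour: the reagents are cheap and classical. O3 arrives as a free hydroxyl, so only the peri methyl ether at O5 needs cleaving afterwards, which is the more dependable of the two chelation-directed cleavages. On this point it is better than the double demethylation of step 8.
- Against it here: bromine must add to the exocyclic alkene while ring A has a CH between two methoxyls, so nuclear bromination is a likely competitor. The alkoxy groups conjugated with the benzofuranone carbonyl lower its electrophilicity, so dehydrobromination back to a bromo-aurone may compete with ring opening. The tosylates may not survive hot alkali in a controlled way and need their own removal step. A ring B aldehyde with this protection must be prepared first.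
- Comparison: in structure it builds ring C last from two finished arenes, while the chosen plan builds ring B last. In mechanism it depends on the relative rates of ring opening and elimination, the chosen plan on cycloaddition to a weak dienophile; neither is free of risk. In step economy the alternative is not shorter once the aurone synthesis, detosylation and O5 demethylation are counted.

Key step: step 7

Remark on the chemistry: 11 and 12 are drawn as single geometric isomers; isomer mixtures are assumed to serve equally, because every sp2 carbon of 12 ends in the aromatic ring B.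

## Route

Step 1
Reactants: 1 1,2,3,5-tetramethoxybenzene; 2 methoxyacetyl chloride
Product: 4 1-(2-hydroxy-3,4,6-trimethoxyphenyl)-2-methoxyethan-1-one, via tetramethoxyphenyl ketone 3 (not isolated)
Conditions: 2 (1.1 equiv), AlCl3 (2.5 equiv), CH2Cl2, 0 °C; add 1; 0 °C → rt; then 1 M HCl
Reagents that add atoms: none
Why: Friedel–Crafts acylation at one of the two symmetry-equivalent free positions of 1 can give only ketone 3; its AlCl3 complex should then lose the methyl group of the ortho methoxyl squeezed between the acyl group and a second methoxyl (twisted out of plane, most Lewis basic, six-membered aluminium chelate), the usual outcome for 2,3,4-trioxygenated aryl ketones, which frees exactly the oxygen that becomes O1. The aliphatic methoxyl and the unchelated aryl methyl ethers should survive at room temperature.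

Step 2
Reactants: 5 3-(trimethylsilyl)prop-2-ynoic acid
Product: 6 3-(trimethylsilyl)prop-2-ynoyl chloride
Conditions: (COCl)2 (1.2 equiv), DMF (cat.), CH2Cl2, 0 °C → rt; concentrate, use crude
Reagents that add atoms: oxalyl chloride, ClC(=O)C(=O)Cl
Why: Acid chloride formation through the chloroiminium (Vilsmeier-type) activator; the silyl cap hinders addition of HCl to the triple bond, and the chloride is used at once.

Step 3
Reactants: 4 1-(2-hydroxy-3,4,6-trimethoxyphenyl)-2-methoxyethan-1-one; 6 3-(trimethylsilyl)prop-2-ynoyl chloride
Product: 8 3,5,7,8-tetramethoxy-2-[(trimethylsilyl)ethynyl]-4H-chromen-4-one, via alkynyl diketone 7 (not isolated)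
Conditions: LiN(SiMe3)2 (3.3 equiv), THF, −78 °C; 6 (1.1 equiv), −78 → −20 °C; AcOH; then TsOH·H2O (0.1 equiv), PhMe, 50 °C
Reagents that add atoms: none
Why: One-pot variant of the Baker–Venkataraman synthesis: the enolate carbon of the phenoxide–enolate dianion of 4 is acylated by 6 (any O-acylated material rearranges under the excess base) and the third equivalent of base stores 7 as its enolate; mild acid then closes the hemiketal at the alkynyl ketone (6-exo-trig) and dehydrates it to the pyranone. Attack on the carbonyl should outrun 6-endo-dig attack of the enol oxygen on the silyl-shielded alkyne.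

Step 4
Reactants: 8 3,5,7,8-tetramethoxy-2-[(trimethylsilyl)ethynyl]-4H-chromen-4-one
Product: 9 2-ethynyl-3,5,7,8-tetramethoxy-4H-chromen-4-one
Conditions: Bu4NF (1.1 equiv), AcOH (1.2 equiv), THF, −20 → 0 °C
Reagents that add atoms: none
Why: Fluoride-induced protodesilylation of an alkynylsilane; the acetic acid buffer and the low temperature should keep fluoride or hydroxide from adding to the electrophilic alkyne terminus or opening the pyranone, and 9 is used promptly.

Step 5
Reactants: 10 methyl 4-methoxy-3-oxobutanoate
Product: 11 methyl (Z)-4-methoxy-3-(trimethylsilyloxy)but-2-enoate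
Conditions: Me3SiCl (1.5 equiv), Et3N (1.6 equiv), PhMe, rt; filter, concentrate
Reagents that add atoms: chlorotrimethylsilane, C[Si](C)(C)Cl
Why: O-Silylation of the enolised β-keto ester under soft enolisation gives the silyl enol ether of the ketone, the standard first stage in making a 1,3-bis(silyloxy)diene.

Step 6
Reactants: 11 methyl (Z)-4-methoxy-3-(trimethylsilyloxy)but-2-enoate
Product: 12 (1Z,3Z)-1,4-dimethoxy-1,3-bis(trimethylsilyloxy)buta-1,3-diene
Conditions: LiN(iPr)2 (1.2 equiv), THF, −78 °C; Me3SiCl (1.3 equiv), −78 → rt; pentane, filtration under Ar, use crude
Reagents that add atoms: chlorotrimethylsilane, C[Si](C)(C)Cl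
Why: Kinetic γ-deprotonation at the methoxy-bearing carbon gives the dienolate, which is silylated on the ester oxygen to the silyl ketene acetal; 4-alkoxy dienes of this class are known and are handled crude with exclusion of moisture.

Step 7
Reactants: 9 2-ethynyl-3,5,7,8-tetramethoxy-4H-chromen-4-one; 12 (1Z,3Z)-1,4-dimethoxy-1,3-bis(trimethylsilyloxy)buta-1,3-diene
Product: 14 2-(2,4-dihydroxy-5-methoxyphenyl)-3,5,7,8-tetramethoxy-4H-chromen-4-one, via cyclohexadiene cycloadduct 13 (not isolated)
Conditions: 12 (3 equiv), PhMe, 110 °C, sealed tube, Ar; then 1 M HCl, THF, rt
Reagents that add atoms: none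
Why: Proposed new method: a normal-electron-demand Diels–Alder reaction between electron-rich 12 and the alkyne of 9, whose LUMO is lowered through the C2=C3–C4=O path of the pyranone (a vinylogous alkynyl ketone), should form C5'–C6' first and C1'–C2' second, either in one very asynchronous step or through a 1,6-Mukaiyama–Michael adduct whose allenyl enolate closes on the oxygen-stabilised cation at the ketene acetal carbon; the closest known reaction type is the cycloaddition–aromatisation of 1-alkoxy-1,3-bis(silyloxy)buta-1,3-dienes with alkynyl ketones and propiolates to 2,4-dihydroxyaryl ketones and esters, and the only new element is the extra C=C between alkyne and carbonyl. Ring B closes by [4+2] cycloaddition to the cyclohexa-1,4-diene 13 (in the stepwise limit a six-membered closure of C1' onto C2'). No stereocentre reaches the product: the two sp3 carbons of 13 form without control and both become aromatic. The step needs regioselectivity, which matched polarity should secure: the largest HOMO coefficient of 12 lies at its methoxy-bearing terminus C4, remote from the ketene acetal, and the largest LUMO coefficient of 9 at the terminal alkyne carbon, the δ-position of the enone, so the methoxyl must end at C5' and the ketal carbon at C2'. It also needs chemoselectivity for the alkyne over C2 of the pyranone, which is fully substituted and shielded by the 3-methoxyl. Aromatisation has one course: C5' holds the only hydrogen on the two sp3 carbons, so acid removes the silyl groups, the hemiketal at C2' expels methanol and the dienone tautomerises to the 2',4'-diol with the 5'-methoxyl intact. The capped O3 and O5 of 9 keep the diene from being quenched and stop O3 from adding to the alkyne.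

Step 8
Reactants: 14 2-(2,4-dihydroxy-5-methoxyphenyl)-3,5,7,8-tetramethoxy-4H-chromen-4-one
Product: 15 2-(2,4-dihydroxy-5-methoxyphenyl)-3,5-dihydroxy-7,8-dimethoxy-4H-chromen-4-one
Conditions: AlBr3 (8 equiv), MeCN, 0 °C → rt; then 2 M HCl, 50 °C
Reagents that add atoms: none
Why: Chelation-directed ether cleavage: AlBr3 binds C4=O together with O5 (six-membered chelate) and with O3 (five-membered chelate) and bromide removes these two methyl groups by SN2 attack, while the unchelated methoxyls at C7, C8 and C5' should react far more slowly in MeCN at or below room temperature. This selective 3,5-demethylation is an established reaction of polymethoxyflavones; a boron trihalide at low temperature would be relied on only for O5, which is why AlBr3 is chosen.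

## Compound list

1 | 1,2,3,5-tetramethoxybenzene | COc1cc(OC)c(OC)c(OC)c1 | starting material
2 | methoxyacetyl chloride | COCC(=O)Cl | starting material
3 | 2-methoxy-1-(2,3,4,6-tetramethoxyphenyl)ethan-1-one | COCC(=O)c1c(OC)c(OC)c(OC)cc1OC | intermediate (not isolated)
4 | 1-(2-hydroxy-3,4,6-trimethoxyphenyl)-2-methoxyethan-1-one | COCC(=O)c1c(O)c(OC)c(OC)cc1OC | intermediate
5 | 3-(trimethylsilyl)prop-2-ynoic acid | C[Si](C)(C)C#CC(=O)O | starting material
6 | 3-(trimethylsilyl)prop-2-ynoyl chloride | C[Si](C)(C)C#CC(=O)Cl | intermediate
7 | 1-(2-hydroxy-3,4,6-trimethoxyphenyl)-2-methoxy-5-(trimethylsilyl)pent-4-yne-1,3-dione (racemic, enolisable; keto form drawn) | COC(C(=O)C#C[Si](C)(C)C)C(=O)c1c(O)c(OC)c(OC)cc1OC | intermediate (not isolated)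
8 | 3,5,7,8-tetramethoxy-2-[(trimethylsilyl)ethynyl]-4H-chromen-4-one | C[Si](C)(C)C#Cc1oc2c(OC)c(OC)cc(OC)c2c(=O)c1OC | intermediate
9 | 2-ethynyl-3,5,7,8-tetramethoxy-4H-chromen-4-one | C#Cc1oc2c(OC)c(OC)cc(OC)c2c(=O)c1OC | intermediate
10 | methyl 4-methoxy-3-oxobutanoate (methyl 4-methoxyacetoacetate) | COCC(=O)CC(=O)OC | starting material
11 | methyl (Z)-4-methoxy-3-(trimethylsilyloxy)but-2-enoate | COC/C(O[Si](C)(C)C)=C/C(=O)OC | intermediate
12 | (1Z,3Z)-1,4-dimethoxy-1,3-bis(trimethylsilyloxy)buta-1,3-diene | CO/C(O[Si](C)(C)C)=C/C(O[Si](C)(C)C)=C/OC | intermediate
13 | 2-[3,6-dimethoxy-4,6-bis(trimethylsilyloxy)cyclohexa-1,4-dien-1-yl]-3,5,7,8-tetramethoxy-4H-chromen-4-one (diastereomer mixture, both centres lost on aromatisation) | COC1C=C(c2oc3c(OC)c(OC)cc(OC)c3c(=O)c2OC)C(OC)(O[Si](C)(C)C)C=C1O[Si](C)(C)C | intermediate (not isolated)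
14 | 2-(2,4-dihydroxy-5-methoxyphenyl)-3,5,7,8-tetramethoxy-4H-chromen-4-one | COc1cc(-c2oc3c(OC)c(OC)cc(OC)c3c(=O)c2OC)c(O)cc1O | intermediate
15 | 2-(2,4-dihydroxy-5-methoxyphenyl)-3,5-dihydroxy-7,8-dimethoxy-4H-chromen-4-one | COc1cc(-c2oc3c(OC)c(OC)cc(O)c3c(=O)c2O)c(O)cc1O | target

## Step count and least certain steps

Total: 8 steps. Longest linear sequence: 5 steps (steps 1, 3, 4, 7, 8 from 1; equally steps 2, 3, 4, 7, 8 from 5).

**Step 7 (key step, proposed new method).** The most likely failure is that thermal decomposition of 12 (silyl migration, hydrolysis) outruns cycloaddition to an alkyne that is activated only vinylogously, or that the reaction stops after the first C–C bond at an open-chain 1,6-adduct. A first remedy within the same disconnection would be Lewis-acid chelation of C4=O and O5 at low temperature. The fallback uses known chemistry, sets out from 12 and 4, and returns at 14. Diene 12 and methyl propiolate, a dienophile class for which this cycloaddition–aromatisation is established (PhMe, 60–80 °C; then dilute HCl), should give, through the cycloadduct methyl 3,6-dimethoxy-4,6-bis(trimethylsilyloxy)cyclohexa-1,4-diene-1-carboxylate F1, methyl 2,4-dihydroxy-5-methoxybenzoate F2. Benzylation (BnBr, K2CO3, DMF) should give methyl 2,4-bis(benzyloxy)-5-methoxybenzoate F3, saponification (LiOH, THF–H2O) 2,4-bis(benzyloxy)-5-methoxybenzoic acid F4, and oxalyl chloride 2,4-bis(benzyloxy)-5-methoxybenzoyl chloride F5. This chloride acylates the dianion of 4 under the conditions of step 3 to 1-[2,4-bis(benzyloxy)-5-methoxyphenyl]-3-(2-hydroxy-3,4,6-trimethoxyphenyl)-2-methoxypropane-1,3-dione F6. Acid cyclodehydration gives 2-[2,4-bis(benzyloxy)-5-methoxyphenyl]-3,5,7,8-tetramethoxy-4H-chromen-4-one F7, and hydrogenolysis (H2, Pd/C, EtOAc) returns to the route at 14.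

**Step 3.** The most likely failures are conjugate addition to the alkynyl ketone during acylation or quench, 6-endo closure of the enol oxygen onto the alkyne during the acid treatment (diverting material to a 4-pyranone), and loss of the silyl cap under the basic conditions. The fallback sets out from 4 and returns at 9, bypassing steps 2–4, by bringing in the alkyne carbon through homologation. Kostanecki–Robinson acylation of 4 (Ac2O, NaOAc, 170 °C) should give 3,5,7,8-tetramethoxy-2-methyl-4H-chromen-4-one F8. SeO2 (1,4-dioxane, reflux) oxidises the vinylogously activated methyl group to 3,5,7,8-tetramethoxy-4-oxo-4H-chromene-2-carbaldehyde F9. Seyferth–Gilbert homologation with the Ohira–Bestmann reagent (dimethyl (1-diazo-2-oxopropyl)phosphonate, K2CO3, MeOH, 0 °C) then gives 9.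

**Step 8.** The most likely failures are over-demethylation at O5', because the aluminium phenoxide formed at O4' can deliver the Lewis acid to the neighbouring methoxyl, and incomplete cleavage at O3, the slower of the two chelated positions. The fallback sets out from 14 and returns at 15 by masking the ring B phenols temporarily. Acetylation (Ac2O, pyridine) should give 4-methoxy-6-(3,5,7,8-tetramethoxy-4-oxo-4H-chromen-2-yl)-1,3-phenylene diacetate F10, in which no phenoxide can direct the reagent to O5'. AlBr3 in MeCN then gives 4-(3,5-dihydroxy-7,8-dimethoxy-4-oxo-4H-chromen-2-yl)-6-methoxy-1,3-phenylene diacetate F11, and methanolysis (K2CO3, MeOH, Ar; then dilute acid) gives 15.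

## Further compounds

F1 | step 7 | methyl 3,6-dimethoxy-4,6-bis(trimethylsilyloxy)cyclohexa-1,4-diene-1-carboxylate (not isolated, diastereomer mixture) | COC(=O)C1=CC(OC)C(O[Si](C)(C)C)=CC1(OC)O[Si](C)(C)C
F2 | step 7 | methyl 2,4-dihydroxy-5-methoxybenzoate | COC(=O)c1cc(OC)c(O)cc1O
F3 | step 7 | methyl 2,4-bis(benzyloxy)-5-methoxybenzoate | COC(=O)c1cc(OC)c(OCc2ccccc2)cc1OCc1ccccc1
F4 | step 7 | 2,4-bis(benzyloxy)-5-methoxybenzoic acid | COc1cc(C(=O)O)c(OCc2ccccc2)cc1OCc1ccccc1
F5 | step 7 | 2,4-bis(benzyloxy)-5-methoxybenzoyl chloride | COc1cc(C(=O)Cl)c(OCc2ccccc2)cc1OCc1ccccc1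
F6 | step 7 | 1-[2,4-bis(benzyloxy)-5-methoxyphenyl]-3-(2-hydroxy-3,4,6-trimethoxyphenyl)-2-methoxypropane-1,3-dione (racemic, enolisable) | COC(C(=O)c1cc(OC)c(OCc2ccccc2)cc1OCc1ccccc1)C(=O)c1c(O)c(OC)c(OC)cc1OC
F7 | step 7 | 2-[2,4-bis(benzyloxy)-5-methoxyphenyl]-3,5,7,8-tetramethoxy-4H-chromen-4-one | COc1cc(-c2oc3c(OC)c(OC)cc(OC)c3c(=O)c2OC)c(OCc2ccccc2)cc1OCc1ccccc1
F8 | step 3 | 3,5,7,8-tetramethoxy-2-methyl-4H-chromen-4-one | Cc1oc2c(OC)c(OC)cc(OC)c2c(=O)c1OC
F9 | step 3 | 3,5,7,8-tetramethoxy-4-oxo-4H-chromene-2-carbaldehyde | O=Cc1oc2c(OC)c(OC)cc(OC)c2c(=O)c1OC
F10 | step 8 | 4-methoxy-6-(3,5,7,8-tetramethoxy-4-oxo-4H-chromen-2-yl)-1,3-phenylene diacetate | COc1cc(-c2oc3c(OC)c(OC)cc(OC)c3c(=O)c2OC)c(OC(C)=O)cc1OC(C)=O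
F11 | step 8 | 4-(3,5-dihydroxy-7,8-dimethoxy-4-oxo-4H-chromen-2-yl)-6-methoxy-1,3-phenylene diacetate | COc1cc(-c2oc3c(OC)c(OC)cc(O)c3c(=O)c2O)c(OC(C)=O)cc1OC(C)=O
A1 | alternative 1 | 2-(benzyloxy)-1-[6-hydroxy-3,4-dimethoxy-2-(methoxymethoxy)phenyl]ethan-1-one | O=C(COCc1ccccc1)c1c(O)cc(OC)c(OC)c1OCOC
A2 | alternative 1 | 4,5-dimethoxy-3-(methoxymethoxy)-2-(trimethylsilyl)phenyl trifluoromethanesulfonate | COCOc1c(OC)c(OC)cc(OS(=O)(=O)C(F)(F)F)c1[Si](C)(C)C
A3 | alternative 1 | benzyloxyacetic acid | OC(=O)COCc1ccccc1
A4 | alternative 2 | 3-(benzyloxy)-2-[2,4-bis(benzyloxy)-5-methoxyphenyl]-8-hydroxy-5,7-dimethoxy-4H-chromen-4-one | O=c1c(OCc2ccccc2)c(-c2cc(OC)c(OCc3ccccc3)cc2OCc2ccccc2)oc2c(O)c(OC)cc(OC)c12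
A5 | alternative 2 | pentacarbonyl{[5-(benzyloxy)-6-[2,4-bis(benzyloxy)-5-methoxyphenyl]-4-oxo-4H-pyran-3-yl](methoxy)methylidene}chromium, Cr(CO)5[C(OMe)(pyranonyl)] | COC(=[Cr](=C=O)(=C=O)(=C=O)(=C=O)=C=O)c1coc(-c2cc(OC)c(OCc3ccccc3)cc2OCc2ccccc2)c(OCc2ccccc2)c1=O
A6 | alternative 2 | methoxyacetylene (methoxyethyne) | COC#C
A7 | alternative 3 | 3-hydroxy-5,7,8-trimethoxy-2-[5-methoxy-2,4-bis(tosyloxy)phenyl]-4H-chromen-4-one | O=c1c(O)c(-c2cc(OC)c(OS(=O)(=O)c3ccc(C)cc3)cc2OS(=O)(=O)c2ccc(C)cc2)oc2c(OC)c(OC)cc(OC)c12
A8 | alternative 3 | 2-bromo-2-{bromo[5-methoxy-2,4-bis(tosyloxy)phenyl]methyl}-4,6,7-trimethoxy-1-benzofuran-3(2H)-one (racemic, diastereomer mixture) | O=C1c2c(OC)cc(OC)c(OC)c2OC1(Br)C(Br)c1cc(OC)c(OS(=O)(=O)c2ccc(C)cc2)cc1OS(=O)(=O)c1ccc(C)cc1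
A9 | alternative 3 | (Z)-4,6,7-trimethoxy-2-[5-methoxy-2,4-bis(tosyloxy)benzylidene]-1-benzofuran-3(2H)-one | O=C1/C(=C/c2cc(OC)c(OS(=O)(=O)c3ccc(C)cc3)cc2OS(=O)(=O)c2ccc(C)cc2)Oc2c(OC)c(OC)cc(OC)c21
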